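In a one-step world free monomer goes into chains and the curve climbs until the charge is used. The west flask, which is the flask asked about, does otherwise.

in all of them: free monomer 0.16 M; initiator 0.42 mM

| flask | impurity | temperature | remark | time |
|---|---|---|---|---|
| west | 0.27 mM | 80 °C | the very flask that is asked about, followed so far |  |
| north-west | 0.41 mM | 86 °C | run made earlier |  |
| flask | 0.27 mM | 80 °C |  | 8.0 h |

- west (time / min: monomer in chains / %): 20.0: 36.6; 60.0: 30.9; 120: 29.1; 180: 27.3; 240: 27.7; 300: 27.2; 360: 27.5
- north-west (time / min: monomer in chains / %): 0.500: 1.3; 1.50: 3.5; 3.00: 6.6; 4.00: 8.3; 6.00: 12.3; 8.00: 14.0; 10.0: 15.6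

(each reading ± 0.5 percentage points)

- beta: at 8.0 h add initiator, 100% of the amount charged, then wait 8.0 h
- alpha: change nothing and wait 8.0 h more
- delta: at 8.0 h raise the temperature by 15 K, then wait 8.0 h
- theta: at 8.0 h take out 90% of the monomer in chains then present, then wait 8.0 h

- monomer in chains, in percent of the free monomer first charged, at 8.0 h
- what to do for the largest gain in monomer in chains; "none" if nothing gains more than 2 percentage points (beta / alpha / delta / theta / none)
- monomer in chains present, with what was taken out counted in, in percent of the free monomer first charged, after beta
- monomer in chains present, with what was taken out counted in, in percent of the free monomer first charged, after delta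

West reads 36.6% at 20.0 min and then falls, so more than one step is at work. First question: has it stopped? We replace the tail from 180 min on by its mean, 27.4%, good to 0.25 percentage points. The later pair of readings differs from the earlier pair by −0.15 points, less than one scatter. So we take the mean as our answer at 8.0 h.

Second question: what stops it? We call the part of the charge standing outside chains on the flat stretch the outside share, 72.6%. West fell 9.2 points from its first reading to the flat stretch, more than the scatter, and a mere stall does not give chains back, so we read the flat line as a balance, not a shortage: thermodynamic, not kinetic, control. Making and unzipping both go through the living end, so we expect extra initiator to change the speed and not the level. Taking chains out leaves the monomer outside where it stood. By our reckoning alpha, beta and theta each gain less than 2 points.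

Third question: does heat move the outside share? The north-west run cannot say, for at 10.0 min it reads 15.6% and its last step is 1.6 points, more than the scatter. It is still climbing, so we leave delta open.

The forecast commits where we do not: 27.4% now, 27.6% after beta, 0.5% after delta, and best choice none, expecting that “chains unzip to nearly zero”.

The flask gives 27.3% at 8.0 h, 27.3% after beta and 35.8% after delta, so the best choice is delta, a gain of 8.4 points.

    free monomer + initiator → living end + monomer in chains (k = 0.110 M⁻¹ s⁻¹, Ea = 46.0 kJ mol⁻¹)
    monomer in chains + living end → free monomer + living end, rate k2*[living end] as long as [monomer in chains] is above zero (k = 0.740 s⁻¹, Ea = 74.0 kJ mol⁻¹)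
    initiator → spent initiator B (k = 5.60 × 10⁻⁷ s⁻¹, Ea = 121 kJ mol⁻¹)
    initiator + impurity → spent initiator A (k = 950 M⁻¹ s⁻¹, Ea = 48.0 kJ mol⁻¹)
    free monomer ⇌ dormant form (K = 1.20, k = 7.90 × 10⁻⁴ s⁻¹, Ea = 93.0 kJ mol⁻¹, ΔH = −61.0 kJ mol⁻¹)
    free monomer + living end → monomer in chains + living end, rate k6*[living end]*[free monomer] (k = 14.0 M⁻¹ s⁻¹, Ea = 56.0 kJ mol⁻¹)
    (constants at 80 °C)

At 480 min the flask holds free monomer 33.0% and dormant form 39.6%. Delta lowers the outside share to 64.2%, less than 72.6%. Carried as an amount, the share also serves a flask charged with 0.27 M, which is 1.69 of our charges: 72.6% divided by that ratio leaves 57.0% in chains, and that flask holds 56.9%.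

(The earlier runs and the new flask stem from a simulated flask with made-up constants, and the scatter is random.)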